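At 2.00 h and 4.00 h of the dawn run, the substrate Q stands at 86.3 % and 74.2 % of its charge. Working with the fraction left, I get 0.0737 h⁻¹ and then 0.0746 h⁻¹ for k, the logarithm of that fraction per hour: within the scatter a pseudo-first-order loss of Q.

in all of them: Q 11 mM; X 16.5 mM; Z 40 µM
- dawn: J 15 µM; run made earlier
- flask: J 7.3 µM
dawn run (percent of the Q charged)

| time / h | L / % | Q / % |
|---|---|---|
| 0.833 | 0.2 | 94.0 |
| 2.00 | 1.9 | 86.3 |
| 4.00 | 8.4 | 74.2 |
| 6.00 | 14.7 | 65.5 |

(scatter of a reading: 1 percentage point)
- factor on the rate of making L when 20 % of the Q are converted if X is charged twice over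
- factor on the rate when 20 % of the Q are converted if Z is charged at 200 µM instead
- the numbers in the tables scatter by 1 percentage point (one standard deviation)
- no earlier run changes the charge of Z; that part of a forecast is a guess
- no earlier run changes the charge of X; that part of a forecast is a guess

The new flask differs from the dawn run in J, and no earlier run changes the charge of Z or shows what J does, so my next link is a guess: each J takes one catalyst Z out of work. That gives W, the working catalyst, Z charged minus J charged 32.7 µM, against 25.0 µM at dawn. If k goes with W, the new flask loses Q at 0.0976 h⁻¹, and 20 % of its Q is converted by 2.29 h.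

The product L lags behind the loss of Q, so something stands between them. If both steps run on W, that species stands at the same level at a given fraction left, and the rate of making L goes with W. The plain charge ratio, 5.00, is the weak link: it counts the Z that J holds, 7.3 µM in the new flask by my guess. Reforged with W, my ratio is 5.89. I make no reckoning for the reagent X, whose charge no earlier run changes.

The forecast gives dbl 1.4 and ratio 2.8, and says “these factors are guesses”. Its ratio is lower than mine.

The flask gives dbl 1.57 and ratio 5.89.

    Q + Z → Z + D (k = 3000 M⁻¹ h⁻¹)
    X + Z + D → Z + L (k = 4.60 × 10⁵ M⁻² h⁻¹)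
    Z + J → E (k = 6.40 × 10⁶ M⁻¹ h⁻¹)

At 2.00 h this flask holds Z at 81.8 % and E at 18.2 % of the catalyst charged, with J at 0 %, and W is 81.8 % of the charge. Its rate of making L at 20 % conversion is 0.401 mM h⁻¹. Scaled by W to the dawn run, that becomes 0.307 mM h⁻¹, and the dawn readings of L between 2.00 h and 4.00 h climb at 0.357 mM h⁻¹.

(The numbers in the tables were computed on assumed constants; scatter was added.)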